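**Plan**
1. Ring labels: ring A carries CH2 (C1), OH (C3) and the ether O (C4). Ring B is the meta-linked O/CH2 ring and ring C the para-linked CH2/O ring. Ring D carries CH2 (C1), the ether O (C3) and OH (C4).
2. Enabling feature: rings B and C with their CH2CH2 bridge are 3,4'-dihydroxybibenzyl (lunularin). Each of its oxygens ends on a carbon (C4 of ring A, C3 of ring D) whose ortho neighbour is a C–OH. That neighbour can be carried as C–NO2 (ring A) or C–CHO (ring D), which makes the ether carbon an SNAr-active C–F.
3. Retrosynthesis: OH(A) goes back to NO2 and OH(D) to CHO, then both aryl–O bonds, O–C4(A) and O–C3(D), are cut together. This gives a mono-silylated lunularin, itself cut at an alkyne–aryl bond, and an A–CH2CH2–D difluoride, cut at CH2–C1(D).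
4. Forward: the B–C bibenzyl (Sonogashira, hydrogenation) and the A–D bibenzyl (Wittig, B-alkyl Suzuki) are made in parallel. The B–O–A bond joins them and the C–O–D bond closes the only new ring, the 20-membered macrocycle, in the same flask.
5. Endgame: CHO to OH by Baeyer–Villiger oxidation, a temporary acetate, then NO2 to NH2 to N2+ to OH, and deacetylation.
6. Stereochemistry: the target has no stereocentre and no stereogenic double bond, so nothing has to be set.

Key step: step 6

Remark: the phenoxide that closes the ring in the key step is listed in its neutral phenol form; in the flask it is the potassium salt.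

**Step 1**
Reactants: 1 4-iodophenol
Product: 2 (4-iodophenoxy)triisopropylsilane
Conditions: TIPSCl, imidazole, DMF, rt
Reagents that add atoms: chlorotriisopropylsilane (TIPSCl), CC(C)[Si](Cl)(C(C)C)C(C)C
Why: Imidazole-promoted O-silylation of a phenol is routine, and the bulky triisopropylsilyl ether is picked because it should withstand amines, hydrogenation and carbonate at room temperature yet yield to fluoride.

**Step 2**
Reactants: 2 (4-iodophenoxy)triisopropylsilane; 3 3-ethynylphenol
Product: 4 3-{[4-(triisopropylsilyloxy)phenyl]ethynyl}phenol
Conditions: PdCl2(PPh3)2 (2 mol %), CuI (4 mol %), Et3N, THF, rt, argon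
Reagents that add atoms: none
Why: The Sonogashira coupling of an aryl iodide with a terminal arylalkyne runs at room temperature under amine base, tolerates the free ring B phenol and the silyl ether, and delivers the B–C carbon skeleton with its two oxygens already told apart.

**Step 3**
Reactants: 4 3-{[4-(triisopropylsilyloxy)phenyl]ethynyl}phenol
Product: 5 3-{2-[4-(triisopropylsilyloxy)phenyl]ethyl}phenol (lunularin with the ring C oxygen silylated and the ring B OH free)
Conditions: H2 (1 atm), 10% Pd/C, EtOAc, rt
Reagents that add atoms: none
Why: Heterogeneous catalytic hydrogenation should saturate the diarylalkyne fully to the CH2CH2 bridge, while aryl silyl ethers and phenols are inert over Pd/C in ethyl acetate.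

**Step 4**
Reactants: 6 4-fluoro-3-nitrobenzaldehyde
Product: 7 4-ethenyl-1-fluoro-2-nitrobenzene (4-fluoro-3-nitrostyrene)
Conditions: Ph3PCH3Br (1.15 equiv), NaHMDS (1.05 equiv), THF, 0 °C; then 6, −78 → 0 °C
Reagents that add atoms: methyltriphenylphosphonium bromide, C[P+](c1ccccc1)(c1ccccc1)c1ccccc1.[Br-]
Why: The Wittig methylenation of the aldehyde is far faster at low temperature than attack at the activated C–F bond, and keeping the phosphonium salt in excess over the amide base leaves no free base to start such a substitution.

**Step 5**
Reactants: 7 4-ethenyl-1-fluoro-2-nitrobenzene; 8 4-bromo-2-fluorobenzaldehyde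
Product: 10 2-fluoro-4-[2-(4-fluoro-3-nitrophenyl)ethyl]benzaldehyde, via B-alkyl-9-BBN adduct 9 (not isolated)
Conditions: 7 (1.1 equiv), 9-BBN (1.0 equiv), THF, 0 °C → rt; then 8 (0.9 equiv), PdCl2(dppf) (3 mol %), anhydrous K3PO4, DMF, 50 °C; non-oxidative work-up
Reagents that add atoms: 9-borabicyclo[3.3.1]nonane (9-BBN), B1C2CCCC1CCC2 (its boron unit is held only in 9; 10 keeps one hydrogen of it)
Why: Anti-Markovnikov hydroboration of the styrene with 9-BBN followed by B-alkyl Suzuki–Miyaura coupling joins the terminal CH2 to the C–Br carbon of ring D; nitro groups are inert to 9-BBN, the styrene is kept in slight excess so that no B–H reaches the aldehyde, and anhydrous phosphate is used so that no hydroxide meets the activated C–F bonds.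

**Step 6**
Reactants: 5 3-{2-[4-(triisopropylsilyloxy)phenyl]ethyl}phenol; 10 2-fluoro-4-[2-(4-fluoro-3-nitrophenyl)ethyl]benzaldehyde
Product: 13 20-membered macrocycle bearing NO2 on ring A plus CHO on ring D, via linear silyl ether 11 (not isolated), via linear phenoxide 12 (not isolated)
Conditions: 5 and 10 (1 equiv each), K2CO3 (1.2 equiv, added last), 4 Å MS, DMSO (0.1 M), 25 °C, argon; then DMSO to 2 mM, 18-crown-6 (0.5 equiv), 95 °C
Reagents that add atoms: none
Why: Each aryl–O bond arises by attack of a phenoxide on a C–F carbon to give an anionic sigma adduct of the Meisenheimer type that expels fluoride, and the closest known reactions are carbonate-mediated diaryl ether synthesis and macrocyclisation on ortho-fluoronitroarenes and ortho-fluorobenzaldehydes and the fluoride-triggered coupling of aryl silyl ethers with activated aryl fluorides. At 25 °C only the ring B oxygen of 5 is free to become a phenoxide and only the nitro-activated C–F of ring A is electrophilic enough to react, which should give 11 and park the first fluoride as sparingly soluble KF. Dilution, 18-crown-6 and heat then bring this fluoride into solution, it removes the triisopropylsilyl group from the ring C oxygen as the silyl fluoride, and phenoxide 12 attacks the ring D carbon ortho to the formyl group. That attack closes the 20-membered ring end to end in an exo mode, with the charge of the adduct taken up by the formyl group outside the new ring, and the fluoride it expels keeps the desilylation going, so a single charge of carbonate carries both substitutions. The selectivity needed is the pairing B–O–A and C–O–D, secured by the silyl mask, by the reactivity gap between the two C–F bonds and by the crown ether acting as a switch, while ring closure over chain growth is secured by the 2 mM dilution. No stereocentre is formed, and ether exchange at the nitro-activated diaryl ether should stay silent because aryloxide leaves far less readily than fluoride and the intramolecular path would need a strained 12-membered spiro adduct.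

**Step 7**
Reactants: 13 macrocycle bearing NO2 on ring A plus CHO on ring D
Product: 15 macrocycle bearing NO2 on ring A plus OH on ring D, via aryl formate 14 (not isolated)
Conditions: mCPBA, CH2Cl2, rt; aq Na2S2O3/NaHCO3 wash; crude 14, K2CO3 (0.2 equiv), MeOH, rt
Reagents that add atoms: 3-chloroperoxybenzoic acid (mCPBA), OOC(=O)c1cccc(Cl)c1
Why: In this Baeyer–Villiger (Dakin-type) oxidation the ring D aryl group, enriched by its ortho aryloxy and para alkyl substituents, should migrate in preference to hydrogen to give formate 14, which mild methanolysis cleaves, while the nitro group and the diaryl ethers ignore the peracid.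

**Step 8**
Reactants: 15 macrocycle bearing NO2 on ring A plus OH on ring D
Product: 16 macrocycle bearing NO2 on ring A plus OAc on ring D
Conditions: Ac2O, pyridine, DMAP (cat.), CH2Cl2, rt
Reagents that add atoms: acetic anhydride, CC(=O)OC(C)=O
Why: Acetylation of the phenol under nucleophilic catalysis is routine and shields the electron-rich ring D from nitrosation and azo coupling in step 10.

**Step 9**
Reactants: 16 macrocycle bearing NO2 on ring A plus OAc on ring D
Product: 17 macrocycle bearing NH2 on ring A plus OAc on ring D
Conditions: H2 (1 atm), 10% Pd/C, EtOAc, rt; used promptly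
Reagents that add atoms: none
Why: Catalytic hydrogenation of a nitroarene to the aniline is fast over Pd/C under neutral conditions that leave the aryl acetate, the diaryl ethers and the bibenzyl bridges untouched.

**Step 10**
Reactants: 17 macrocycle bearing NH2 on ring A plus OAc on ring D
Product: 19 macrocycle bearing OH on ring A plus OAc on ring D, via diazonium tetrafluoroborate 18 (not isolated)
Conditions: t-BuONO (1.05 equiv), HBF4 (48% aq), MeCN, 0 °C; then Cu(NO3)2·3H2O (large excess), Cu2O, H2O, rt
Reagents that add atoms: water, O (the new phenol oxygen); tert-butyl nitrite, CC(C)(C)ON=O (its nitrogen is held only in 18); tetrafluoroboric acid, [H+].F[B-](F)(F)F (counter-ion of 18 only)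
Why: Diazotisation is followed by a Sandmeyer-type hydroxylation in which monovalent copper from Cu2O reduces the diazonium ion to the aryl radical at room temperature and the large excess of divalent copper from Cu(NO3)2 captures it with water faster than it can attack ring B or abstract hydrogen, a sequence with precedent on ortho-aryloxyanilines inside macrocyclic diaryl ethers.

**Step 11**
Reactants: 19 macrocycle bearing OH on ring A plus OAc on ring D
Product: 20 target CNP0329842.0
Conditions: K2CO3 (0.3 equiv), MeOH–THF, rt, argon; aq NH4Cl
Reagents that add atoms: none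
Why: Base-catalysed transesterification of an aryl acetate with methanol is fast at room temperature and touches nothing else in the macrocycle, air being excluded to spare the electron-rich phenols.

**Compound list**
1 | 4-iodophenol | Oc1ccc(I)cc1 | starting material
2 | (4-iodophenoxy)triisopropylsilane | CC(C)[Si](Oc1ccc(I)cc1)(C(C)C)C(C)C | intermediate
3 | 3-ethynylphenol | C#Cc1cccc(O)c1 | starting material
4 | 3-{[4-(triisopropylsilyloxy)phenyl]ethynyl}phenol | Oc1cccc(C#Cc2ccc(O[Si](C(C)C)(C(C)C)C(C)C)cc2)c1 | intermediate
5 | 3-{2-[4-(triisopropylsilyloxy)phenyl]ethyl}phenol (lunularin mono-silyl ether, ring B OH free) | Oc1cccc(CCc2ccc(O[Si](C(C)C)(C(C)C)C(C)C)cc2)c1 | intermediate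
6 | 4-fluoro-3-nitrobenzaldehyde | O=Cc1ccc(F)c(c1)[N+](=O)[O-] | starting material
7 | 4-ethenyl-1-fluoro-2-nitrobenzene | C=Cc1ccc(F)c(c1)[N+](=O)[O-] | intermediate
8 | 4-bromo-2-fluorobenzaldehyde | O=Cc1ccc(Br)cc1F | starting material
9 | 9-[2-(4-fluoro-3-nitrophenyl)ethyl]-9-borabicyclo[3.3.1]nonane (not isolated) | O=[N+]([O-])c1cc(CCB2C3CCCC2CCC3)ccc1F | intermediate
10 | 2-fluoro-4-[2-(4-fluoro-3-nitrophenyl)ethyl]benzaldehyde | O=Cc1ccc(CCc2ccc(F)c(c2)[N+](=O)[O-])cc1F | intermediate
11 | linear silyl ether: B–O–A ether formed, ring C OTIPS and ring D C–F intact (not isolated) | O=Cc1ccc(CCc2ccc(Oc3cccc(CCc4ccc(O[Si](C(C)C)(C(C)C)C(C)C)cc4)c3)c(c2)[N+](=O)[O-])cc1F | intermediate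
12 | linear phenoxide, drawn as the neutral ring C phenol (not isolated) | O=Cc1ccc(CCc2ccc(Oc3cccc(CCc4ccc(O)cc4)c3)c(c2)[N+](=O)[O-])cc1F | intermediate
13 | 20-membered macrocycle, NO2 on ring A (ortho to O), CHO on ring D (ortho to O) | O=[N+]([O-])c1cc2ccc1Oc1cccc(c1)CCc1ccc(cc1)Oc1cc(ccc1C=O)CC2 | intermediate
14 | macrocycle, NO2 on ring A, formyloxy on ring D (not isolated) | O=[N+]([O-])c1cc2ccc1Oc1cccc(c1)CCc1ccc(cc1)Oc1cc(ccc1OC=O)CC2 | intermediate
15 | macrocycle, NO2 on ring A, OH on ring D | O=[N+]([O-])c1cc2ccc1Oc1cccc(c1)CCc1ccc(cc1)Oc1cc(ccc1O)CC2 | intermediate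
16 | macrocycle, NO2 on ring A, OAc on ring D | O=[N+]([O-])c1cc2ccc1Oc1cccc(c1)CCc1ccc(cc1)Oc1cc(ccc1OC(C)=O)CC2 | intermediate
17 | macrocycle, NH2 on ring A, OAc on ring D | Nc1cc2ccc1Oc1cccc(c1)CCc1ccc(cc1)Oc1cc(ccc1OC(C)=O)CC2 | intermediate
18 | macrocycle, diazonium tetrafluoroborate on ring A, OAc on ring D (not isolated) | N#[N+]c1cc2ccc1Oc1cccc(c1)CCc1ccc(cc1)Oc1cc(ccc1OC(C)=O)CC2.F[B-](F)(F)F | intermediate
19 | macrocycle, OH on ring A, OAc on ring D | Oc1cc2ccc1Oc1cccc(c1)CCc1ccc(cc1)Oc1cc(ccc1OC(C)=O)CC2 | intermediate
20 | CNP0329842.0 | Oc1cc2ccc1Oc1cccc(c1)CCc1ccc(cc1)Oc1cc(ccc1O)CC2 | target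

**Total step count:** 11
**Longest linear sequence:** 9 steps (steps 1–3, then 6–11)

**Steps most likely to fail**

**Step 6.** Two things may go wrong.
- The silyl group may be lost early, or migrate from phenoxide to phenoxide, during the first stage. That would blur the pairing of oxygens and rings.
- Ring closure at the formyl-activated C–F bond may be too slow at 2 mM. Chain growth between molecules, or hydrolysis of the C–F bond by traces of water, would then take over.

Fallback (from 5, with 8 and 9, back at 13): the two substitutions are run in the opposite order. The sluggish one is then intermolecular and concentrated, and the ring is closed at the fast nitro-activated fluoride. The ring B phenol of 5 is capped with MOMCl and iPr2NEt in CH2Cl2 to give the methoxymethyl silyl bis-ether F1. Catalytic CsF in DMSO at 100 °C and 0.5 M couples its ring C silyl ether directly with 8 to give the bromo diaryl ether aldehyde F2. B-alkyl Suzuki–Miyaura coupling of F2 with borane 9 under the conditions of step 5 attaches ring A and gives the protected seco compound F3. Aqueous HCl in THF removes the methoxymethyl group to give the seco phenol F4. K2CO3 in DMSO at 2 mM and room temperature then closes the same 20-membered ring through the ring B oxygen and returns to 13.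

**Step 5.** Three things may go wrong.
- The base or traces of hydroxide may displace the nitro-activated fluoride at 50 °C.
- Residual B–H, or hydride transfer from the B-alkyl borane, may reduce the formyl group.
- β-Hydride elimination or protodeboronation may occur in place of transmetallation.

Fallback (from 7 and 8, back at 10): the bridge is made as an alkene and then saturated without a hydrogenation catalyst. Compound 8 is converted with ethylene glycol and catalytic TsOH (toluene, Dean–Stark) into the bromo dioxolane F5. A Heck reaction with 7 (Pd(OAc)2, P(o-tol)3, Cy2NMe, DMF, 90 °C) gives the (E)-stilbene acetal F6. Diimide generated from potassium azodicarboxylate and AcOH at room temperature saturates the C=C bond without touching the nitro group and gives the bibenzyl acetal F7. Aqueous HCl in THF then frees the aldehyde 10.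

**Step 10.** Three things may go wrong.
- The aryl radical or cation may attack the neighbouring ring B (Pschorr-type ring closure).
- Hydrogen abstraction may remove the nitrogen function without oxygenation.
- The diazonium salt may dissolve poorly in the aqueous copper medium.

Fallback (from 17, back at 20): the C–O bond is made by metal-catalysed hydroxylation of an aryl halide. One-pot diazotisation–iodination of 17 (NaNO2, KI, TsOH, MeCN, rt), in which iodide traps the aryl radical very fast, gives the aryl iodide acetate F8. CuI, 1,10-phenanthroline and KOH in DMSO–H2O at 100 °C under argon replace iodide by hydroxide and saponify the acetate in the same operation. Acidification should then give 20 directly.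

**Further compounds**
F1 | step 6 | methoxymethyl silyl bis-ether: 1-(methoxymethoxy)-3-{2-[4-(triisopropylsilyloxy)phenyl]ethyl}benzene | COCOc1cccc(CCc2ccc(O[Si](C(C)C)(C(C)C)C(C)C)cc2)c1
F2 | step 6 | bromo diaryl ether aldehyde: 4-bromo-2-(4-{2-[3-(methoxymethoxy)phenyl]ethyl}phenoxy)benzaldehyde | O=Cc1ccc(Br)cc1Oc1ccc(CCc2cccc(OCOC)c2)cc1
F3 | step 6 | protected seco compound: 4-[2-(4-fluoro-3-nitrophenyl)ethyl]-2-(4-{2-[3-(methoxymethoxy)phenyl]ethyl}phenoxy)benzaldehyde | O=Cc1ccc(CCc2ccc(F)c(c2)[N+](=O)[O-])cc1Oc1ccc(CCc2cccc(OCOC)c2)cc1
F4 | step 6 | seco phenol: 4-[2-(4-fluoro-3-nitrophenyl)ethyl]-2-{4-[2-(3-hydroxyphenyl)ethyl]phenoxy}benzaldehyde | O=Cc1ccc(CCc2ccc(F)c(c2)[N+](=O)[O-])cc1Oc1ccc(CCc2cccc(O)c2)cc1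
F5 | step 5 | bromo dioxolane: 2-(4-bromo-2-fluorophenyl)-1,3-dioxolane | Fc1cc(Br)ccc1C1OCCO1
F6 | step 5 | (E)-stilbene acetal: 2-{2-fluoro-4-[(E)-2-(4-fluoro-3-nitrophenyl)ethenyl]phenyl}-1,3-dioxolane | O=[N+]([O-])c1cc(/C=C/c2ccc(C3OCCO3)c(F)c2)ccc1F
F7 | step 5 | bibenzyl acetal: 2-{2-fluoro-4-[2-(4-fluoro-3-nitrophenyl)ethyl]phenyl}-1,3-dioxolane | O=[N+]([O-])c1cc(CCc2ccc(C3OCCO3)c(F)c2)ccc1F
F8 | step 10 | aryl iodide acetate: macrocycle with iodine on ring A and OAc on ring D | Ic1cc2ccc1Oc1cccc(c1)CCc1ccc(cc1)Oc1cc(ccc1OC(C)=O)CC2
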